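- In percent of the starting material charged, the unit of the question, this flask holds 10.0% more first nucleophile than starting material, and before charging I must decide whether first nucleophile can stay at 0.275 M when starting material rises to 0.25 M.

| setting | grey | flask |
|---|---|---|
| starting material | 0.12 M (fed, over 2.0 h) | 0.25 M (fed, over 2.0 h) |
| first nucleophile | 0.275 M | 0.275 M |
| solid second nucleophile | 0.237 M | 0.237 M |
| remark | run made earlier; the fed solution adds 0.25 times the starting volume | the fed solution adds 0.25 times the starting volume |
| time |  | 2.0 h |

grey run (percent of the starting material charged)

| time / min | other capture product / % | target / % |
|---|---|---|
| 2.50 | 1 | 0 |
| 8.00 | 1 | 0 |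
| 12.0 | 5 | 3 |
| 20.0 | 0 | 8 |
| 30.0 | 1 | 16 |
| 40.0 | 2 | 23 |

(readings scatter by 2 percentage points)

- charges are per starting volume, the dose included; the dosed solution carries all of it
- given per volume of solution although it is solid: solid second nucleophile
- what may be going on: starting material -> intermediate; first nucleophile -> decomposed reagent; second nucleophile + intermediate -> other capture product; solid second nucleophile <-> second nucleophile; first nucleophile + intermediate -> target; first nucleophile -> decomposition product
- at the start none of the solid second nucleophile is in solution
- percentages count the whole charge, also what has not yet gone in

1. amount of other capture product in percent of the starting material charged, at 12 min, 40 min and 2.0 h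

- I count turnovers: each target uses one first nucleophile, so I carry the excess margin, (c(first nucleophile) − c(starting material)) / c(starting material) taken from the charges, which is how much first nucleophile can go elsewhere while the charge of starting material, the limiting reagent on paper, is still covered.
- The earlier run had an excess margin of 129%, far wider than the flask's, so its good showing does not carry over by itself.
- Its readings stop at 40.0 min, with 2% other capture product against 23% target and a scatter of 2 percentage points, and none of them is a reading of first nucleophile, so they give me no size for the possible loss to decomposed reagent.
- My own reckoning therefore gives a limit and no figure: any loss of first nucleophile beyond the excess margin comes out of what can become target, so I leave the dose and the solid second nucleophile as they stand, run the flask as written, and raise first nucleophile next time if the loss exceeds the margin.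
- The forecast, made from the same runs, does give figures: 1%, 2.5% and 15% at the three asked times, on the ground that the “competition ratio therefore worsens late in the feed”, and it calls its last figure quite uncertain.
- The flask gives 0.158%, 2.47% and 26.2%, so the last value lies 11 points above the forecast.

    starting material → intermediate (k = 0.00180 /s)
    first nucleophile → decomposed reagent (k = 9.60 × 10⁻⁵ /s)
    second nucleophile + intermediate → other capture product (k = 0.240 /M/s)
    solid second nucleophile ⇌ second nucleophile, rate k4*(cs4 - [second nucleophile]) while solid is left; crystals form when [second nucleophile] > cs4 (solubility = 0.130 M, k = 6.40 × 10⁻⁴ /s)
    first nucleophile + intermediate → target (k = 0.810 /M/s)
    first nucleophile → decomposition product (k = 7.40 × 10⁻⁷ /s)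

- While starting material was being dosed, first nucleophile fell from 42.1% of its charge at 1.00 h to 7.73% at 2.00 h, as second nucleophile went from 0.106 M to 0.104 M and other capture product rose from 5.67% to 26.2%. From the start of the flask up to 2.00 h, first nucleophile also went to decomposed reagent, which stands at 0.0709 M in the grown volume, and that is 35.4% of the starting material charged against the excess margin of 10.0%. The simulated run with twice the first nucleophile, other amounts unchanged, has an excess margin of 120% and gives 11.2% other capture product.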